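The route rests on cutting the C4–C4a bond of upper ring C. Upper C4 is doubly benzylic, bonded to lower C6 and, in the target, to C4a of upper ring A, so it serves as the electrophile. In the precursor a trans-epoxide spans upper C3–C4 of an open-chain aryl ether in which C2 and C3 are already set. A Lewis acid lets the free ortho carbon of the 2,3-bis(benzyloxy)phenyl ether attack C4 with inversion; one operation closes ring C, forms C4–C4a and fixes the 2,3-cis-3,4-trans pattern. The acetyl group on lower ring A then grows lower ring C through a chalcone under reagent control.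

Key step: step 11

Assumption: gallacetophenone, 3,4-bis(benzyloxy)benzaldehyde, 2,3-dihydroxybenzaldehyde and 4-(benzyloxy)benzaldehyde are bought; the oxygen of lower ring A next to the acetyl group is carried as a methoxymethyl ether, because it must later be freed alone, by mild acid, to close lower ring C.

Step 1
Reactants: 1 gallacetophenone (2',3',4'-trihydroxyacetophenone)
Product: 2 1-[3,4-bis(benzyloxy)-2-hydroxyphenyl]ethan-1-one
Conditions: BnBr (2.1 equiv), K2CO3 (2.2 equiv), acetone, reflux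
Reagents that add atoms: benzyl bromide, BrCc1ccccc1
Why: Williamson ether synthesis; the hydroxyl next to the acetyl group is hydrogen-bonded to the carbonyl oxygen and is the least nucleophilic, so two equivalents of benzyl bromide should alkylate only O3 and O4.

Step 2
Reactants: 2 1-[3,4-bis(benzyloxy)-2-hydroxyphenyl]ethan-1-one
Product: 3 1-[3,4-bis(benzyloxy)-5-bromo-2-hydroxyphenyl]ethan-1-one
Conditions: NBS (1.05 equiv), MeCN, 0 °C
Reagents that add atoms: N-bromosuccinimide, O=C1CCC(=O)N1Br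
Why: Electrophilic aromatic bromination; C5 is para to the free phenol and ortho to a benzyloxy group, whereas C6 is ortho to the acetyl group and meta to the phenol, so bromine should enter at C5.

Step 3
Reactants: 3 1-[3,4-bis(benzyloxy)-5-bromo-2-hydroxyphenyl]ethan-1-one
Product: 4 1-[3,4-bis(benzyloxy)-5-bromo-2-(methoxymethoxy)phenyl]ethan-1-one
Conditions: NaH, DMF, 0 °C; MOMCl, 0 °C to rt
Reagents that add atoms: chloromethyl methyl ether, COCCl
Why: Williamson-type O-alkylation of the sodium phenoxide; the acetal survives base, palladium, titanium alkoxide and Mitsunobu conditions and is later removed by mild acid.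

Step 4
Reactants: 5 3,4-bis(benzyloxy)benzaldehyde
Product: 6 rac-1-[3,4-bis(benzyloxy)phenyl]prop-2-yn-1-ol
Conditions: HC≡CMgBr (0.5 M in THF), THF, 0 °C; aq. NH4Cl
Reagents that add atoms: ethynylmagnesium bromide, C#C[Mg]Br
Why: Grignard addition of an acetylide to an aldehyde; the carbinol is racemic here and is resolved in step 7.

Step 5
Reactants: 6 rac-1-[3,4-bis(benzyloxy)phenyl]prop-2-yn-1-ol
Product: 9 rac-(E)-1-[3,4-bis(benzyloxy)phenyl]-3-(4,4,5,5-tetramethyl-1,3,2-dioxaborolan-2-yl)prop-2-en-1-ol, via O-boryl alkyne 7 (not isolated), via O-boryl alkenylboronate 8 (not isolated)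
Conditions: HBpin (2.5 equiv), Cp2ZrHCl (10 mol %), Et3N (10 mol %), CH2Cl2, rt; then H2O work-up
Reagents that add atoms: pinacolborane, CC1(C)OBOC1(C)C
Why: Cp2ZrHCl-catalysed hydroboration of a terminal alkyne, a syn anti-Markovnikov addition that gives the (E)-1-alkenylboronate; the hydroxyl is masked in the flask as its borate and freed again on aqueous work-up.

Step 6
Reactants: 4 1-[3,4-bis(benzyloxy)-5-bromo-2-(methoxymethoxy)phenyl]ethan-1-one; 9 rac-(E)-1-[3,4-bis(benzyloxy)phenyl]-3-(4,4,5,5-tetramethyl-1,3,2-dioxaborolan-2-yl)prop-2-en-1-ol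
Product: 10 rac-1-{3,4-bis(benzyloxy)-5-[(E)-3-[3,4-bis(benzyloxy)phenyl]-3-hydroxyprop-1-en-1-yl]-2-(methoxymethoxy)phenyl}ethan-1-one
Conditions: Pd(dppf)Cl2 (5 mol %), K3PO4 (aq.), 1,4-dioxane, 70 °C
Reagents that add atoms: none
Why: Suzuki–Miyaura coupling (oxidative addition of the aryl bromide to zerovalent palladium, transmetalation, reductive elimination) joins lower C6 to the side chain with the E geometry kept; ketone, acetal and free hydroxyl tolerate the phosphate base.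

Step 7
Reactants: 10 rac-1-{3,4-bis(benzyloxy)-5-[(E)-3-[3,4-bis(benzyloxy)phenyl]-3-hydroxyprop-1-en-1-yl]-2-(methoxymethoxy)phenyl}ethan-1-one
Product: 11 1-{3,4-bis(benzyloxy)-5-[(2S,3S)-3-{(S)-[3,4-bis(benzyloxy)phenyl](hydroxy)methyl}oxiran-2-yl]-2-(methoxymethoxy)phenyl}ethan-1-one
Conditions: Ti(OiPr)4 (1.0 equiv), diisopropyl L-(+)-tartrate (1.2 equiv), TBHP (0.5 equiv, in isooctane), 4 Å MS, CH2Cl2, −20 °C, stopped near half conversion
Reagents that add atoms: tert-butyl hydroperoxide, CC(C)(C)OO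
Why: Sharpless asymmetric epoxidation run as a kinetic resolution; with the L-(+)-tartrate the (R)-carbinol is the fast enantiomer and should be epoxidised to the erythro (2S,3S)-epoxy alcohol, so the catalyst sets upper C3 and C4 and selects the carbinol configuration, while the slow (S)-alcohol stays behind and is removed by chromatography.

Step 8
Reactants: 12 2,3-dihydroxybenzaldehyde
Product: 13 2,3-bis(benzyloxy)benzaldehyde
Conditions: BnBr (2.3 equiv), K2CO3, DMF, 60 °C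
Reagents that add atoms: benzyl bromide, BrCc1ccccc1
Why: Williamson ether synthesis on both phenols.

Step 9
Reactants: 13 2,3-bis(benzyloxy)benzaldehyde
Product: 15 2,3-bis(benzyloxy)phenol, via aryl formate 14 (not isolated)
Conditions: mCPBA, CH2Cl2, 0 °C to rt; then K2CO3 (cat.), MeOH, rt
Reagents that add atoms: 3-chloroperbenzoic acid, O=C(OO)c1cccc(Cl)c1
Why: Baeyer–Villiger oxidation of an electron-rich benzaldehyde (aryl migration, Dakin-type outcome) gives the aryl formate, which methanolysis turns into the phenol.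

Step 10
Reactants: 11 1-{3,4-bis(benzyloxy)-5-[(2S,3S)-3-{(S)-[3,4-bis(benzyloxy)phenyl](hydroxy)methyl}oxiran-2-yl]-2-(methoxymethoxy)phenyl}ethan-1-one; 15 2,3-bis(benzyloxy)phenol
Product: 16 1-{5-[(2S,3R)-3-{(R)-[2,3-bis(benzyloxy)phenoxy][3,4-bis(benzyloxy)phenyl]methyl}oxiran-2-yl]-3,4-bis(benzyloxy)-2-(methoxymethoxy)phenyl}ethan-1-one
Conditions: PPh3 (1.5 equiv), DIAD (1.5 equiv), toluene, −20 to 0 °C
Reagents that add atoms: none
Why: Mitsunobu etherification; the phenol displaces the activated hydroxyl by SN2 with inversion, which turns the erythro carbinol into the threo aryl ether (C2 now R) that maps onto a 2,3-cis flavan.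

Step 11
Reactants: 16 1-{5-[(2S,3R)-3-{(R)-[2,3-bis(benzyloxy)phenoxy][3,4-bis(benzyloxy)phenyl]methyl}oxiran-2-yl]-3,4-bis(benzyloxy)-2-(methoxymethoxy)phenyl}ethan-1-one
Product: 17 1-{3,4-bis(benzyloxy)-5-[(2R,3R,4R)-7,8-bis(benzyloxy)-2-[3,4-bis(benzyloxy)phenyl]-3-hydroxy-3,4-dihydro-2H-chromen-4-yl]-2-(methoxymethoxy)phenyl}ethan-1-one (2,3-cis-3,4-trans)
Conditions: BF3·OEt2 (2.5 equiv), CH2Cl2, −78 °C; Et3N then aq. NaHCO3 at −78 °C
Reagents that add atoms: none
Why: BF3 binds the epoxide oxygen and lengthens the C4–O bond, which is benzylic to lower ring A and helped by its ortho and para alkoxy groups, and the only free ortho carbon of the 2,3-bis(benzyloxy)phenyl ether (future C4a, para to the O7 benzyl ether) attacks C4 from the side opposite the departing oxygen. The closest known reaction type is the Lewis-acid-mediated intramolecular Friedel–Crafts alkylation of arenes by benzylic epoxides (epoxy–arene cyclisation of aryl ethers to trans-4-arylchroman-3-ols). Upper ring C closes in the 6-endo-tet mode, which benzylic activation of the distal epoxide carbon makes available. C4 is the one new stereocentre and is controlled by inversion at C4 of the trans-epoxide (or, should the ion pair open fully, by closure with the lower aryl group anti to O3), which places the aryl group trans to the 3-hydroxyl while C2 and C3 are untouched, so the 2,3-cis-3,4-trans array results. The step needs opening at C4 and not C3, and closure by ring A and not by ring B of the upper unit (which would give an indane); the first is secured by the cation-stabilising lower ring, the second by the six-membered transition state and by the attacking carbon being ortho and para to two oxygens. The acetyl group, which draws on the same two oxygens, keeps the epoxide from ionising before the arene is in place, and the methoxymethyl ether is expected to survive BF3·OEt2 for minutes at −78 °C.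

Step 12
Reactants: 17 1-{3,4-bis(benzyloxy)-5-[(2R,3R,4R)-7,8-bis(benzyloxy)-2-[3,4-bis(benzyloxy)phenyl]-3-hydroxy-3,4-dihydro-2H-chromen-4-yl]-2-(methoxymethoxy)phenyl}ethan-1-one; 18 4-(benzyloxy)benzaldehyde
Product: 19 (E)-1-{3,4-bis(benzyloxy)-5-[(2R,3R,4R)-7,8-bis(benzyloxy)-2-[3,4-bis(benzyloxy)phenyl]-3-hydroxy-3,4-dihydro-2H-chromen-4-yl]-2-(methoxymethoxy)phenyl}-3-[4-(benzyloxy)phenyl]prop-2-en-1-one
Conditions: KOH (50% aq.), EtOH–THF, rt
Reagents that add atoms: none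
Why: Claisen–Schmidt condensation of the methyl ketone with a non-enolisable aldehyde gives the (E)-chalcone; benzyl ethers, the acetal and the hindered upper 3-hydroxyl are inert to aqueous base.

Step 13
Reactants: 19 (E)-chalcone of step 12
Product: 20 {3,4-bis(benzyloxy)-5-[(2R,3R,4R)-7,8-bis(benzyloxy)-2-[3,4-bis(benzyloxy)phenyl]-3-hydroxy-3,4-dihydro-2H-chromen-4-yl]-2-(methoxymethoxy)phenyl}{(2R,3S)-3-[4-(benzyloxy)phenyl]oxiran-2-yl}methanone
Conditions: poly-L-leucine, urea·H2O2, DBU, THF, rt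
Reagents that add atoms: hydrogen peroxide (from its urea adduct), OO
Why: Juliá–Colonna epoxidation; the helical poly-L-leucine directs hydroperoxide to one face of the (E)-enone and should give the (2R,3S)-trans-epoxy ketone, which fixes lower C3 by catalyst control (the remote upper unit cannot choose the face), and any minor diastereomer can be removed by chromatography.

Step 14
Reactants: 20 (2R,3S)-epoxy ketone of step 13
Product: 22 (2R,3R)-7,8-bis(benzyloxy)-6-[(2R,3R,4R)-7,8-bis(benzyloxy)-2-[3,4-bis(benzyloxy)phenyl]-3-hydroxy-3,4-dihydro-2H-chromen-4-yl]-2-[4-(benzyloxy)phenyl]-3-hydroxy-2,3-dihydro-4H-chromen-4-one (lower ring C 2,3-trans), via 2-hydroxyaryl epoxy ketone 21 (not isolated)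
Conditions: conc. HCl (cat.), MeOH–THF, 50 °C
Reagents that add atoms: none
Why: Acid removes the methoxymethyl group and the freed phenol opens the protonated epoxide at its benzylic carbon (6-endo), the established chalcone epoxide to dihydroflavonol cyclisation; C3 is kept from the epoxide and C2 forms trans to it, giving the (2R,3R) ring.

Step 15
Reactants: 22 (2R,3R)-trans-dihydroflavonol of step 14
Product: 23 (2R,3S)-7,8-bis(benzyloxy)-6-[(2R,3R,4R)-7,8-bis(benzyloxy)-2-[3,4-bis(benzyloxy)phenyl]-3-hydroxy-3,4-dihydro-2H-chromen-4-yl]-2-[4-(benzyloxy)phenyl]-4-oxo-3,4-dihydro-2H-chromen-3-yl formate (lower ring C 2,3-cis)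
Conditions: HCO2H, PPh3, DIAD, THF, 0 °C
Reagents that add atoms: formic acid, O=CO
Why: Mitsunobu inversion of an α-ketol; formate displaces the oxyphosphonium at lower C3 by SN2, which is fast next to a carbonyl group, and gives the 2,3-cis formate, while the upper 3-hydroxyl, whose rear face is blocked by the axial 4-aryl group, is not expected to be displaced.

Step 16
Reactants: 23 (2R,3S)-cis formate of step 15
Product: 24 (2R,3S)-6-[(2R,3R,4S)-2-(3,4-dihydroxyphenyl)-3,7,8-trihydroxy-3,4-dihydro-2H-chromen-4-yl]-7,8-dihydroxy-2-(4-hydroxyphenyl)-4-oxo-3,4-dihydro-2H-chromen-3-yl formate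
Conditions: H2 (1 atm), Pd(OH)2/C, EtOAc–MeOH, rt
Reagents that add atoms: none
Why: Hydrogenolysis of the seven O-benzyl groups; the C4 ketone, the formate and the ring C–O bonds should survive these mild neutral conditions, as in debenzylations of protected flavan-3-ols and dihydroflavonols, and no benzylic hydroxyl is yet present at lower C4.

Step 17
Reactants: 24 heptaphenolic cis formate of step 16
Product: 26 (2R,3R,4R)-6-[(2R,3R,4S)-2-(3,4-dihydroxyphenyl)-3,7,8-trihydroxy-3,4-dihydro-2H-chromen-4-yl]-2-(4-hydroxyphenyl)-3,4-dihydro-2H-chromene-3,4,7,8-tetrol (CNP0174688.1), via 3-O-formyl flavan-3,4-diol 25 (not isolated)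
Conditions: NaBH4, MeOH, 0 °C to rt, argon; work-up at pH 6–7
Reagents that add atoms: none
Why: Borohydride reduction of a 3-oxygenated chromanone, as used to turn dihydroflavonols into flavan-3,4-diols; hydride should add to C4 anti to the axial 3-acyloxy group so that H2, H3 and H4 are all cis (C4 R), and the formate is then lost by methanolysis in the basic medium.

Compound list
1 | gallacetophenone (2',3',4'-trihydroxyacetophenone) | CC(=O)c1ccc(O)c(O)c1O | starting material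
2 | 1-[3,4-bis(benzyloxy)-2-hydroxyphenyl]ethan-1-one | CC(=O)c1ccc(OCc9ccccc9)c(OCc9ccccc9)c1O | intermediate
3 | 1-[3,4-bis(benzyloxy)-5-bromo-2-hydroxyphenyl]ethan-1-one | CC(=O)c1cc(Br)c(OCc9ccccc9)c(OCc9ccccc9)c1O | intermediate
4 | 1-[3,4-bis(benzyloxy)-5-bromo-2-(methoxymethoxy)phenyl]ethan-1-one | CC(=O)c1cc(Br)c(OCc9ccccc9)c(OCc9ccccc9)c1OCOC | intermediate
5 | 3,4-bis(benzyloxy)benzaldehyde | O=Cc1ccc(OCc9ccccc9)c(OCc9ccccc9)c1 | starting material
6 | rac-1-[3,4-bis(benzyloxy)phenyl]prop-2-yn-1-ol | C#CC(O)c1ccc(OCc9ccccc9)c(OCc9ccccc9)c1 | intermediate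
7 | O-boryl alkyne: rac-2-({1-[3,4-bis(benzyloxy)phenyl]prop-2-yn-1-yl}oxy)-4,4,5,5-tetramethyl-1,3,2-dioxaborolane | C#CC(OB2OC(C)(C)C(C)(C)O2)c1ccc(OCc9ccccc9)c(OCc9ccccc9)c1 | intermediate
8 | O-boryl alkenylboronate: rac-(E) bis-boryl compound, one pinacolboryl group on oxygen and one on the alkene terminus | CC1(C)OB(/C=C/C(OB2OC(C)(C)C(C)(C)O2)c2ccc(OCc9ccccc9)c(OCc9ccccc9)c2)OC1(C)C | intermediate
9 | rac-(E)-1-[3,4-bis(benzyloxy)phenyl]-3-(4,4,5,5-tetramethyl-1,3,2-dioxaborolan-2-yl)prop-2-en-1-ol | CC1(C)OB(/C=C/C(O)c2ccc(OCc9ccccc9)c(OCc9ccccc9)c2)OC1(C)C | intermediate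
10 | rac-1-{3,4-bis(benzyloxy)-5-[(E)-3-[3,4-bis(benzyloxy)phenyl]-3-hydroxyprop-1-en-1-yl]-2-(methoxymethoxy)phenyl}ethan-1-one (racemic at the carbinol carbon) | CC(=O)c1cc(/C=C/C(O)c2ccc(OCc9ccccc9)c(OCc9ccccc9)c2)c(OCc9ccccc9)c(OCc9ccccc9)c1OCOC | intermediate
11 | 1-{3,4-bis(benzyloxy)-5-[(2S,3S)-3-{(S)-[3,4-bis(benzyloxy)phenyl](hydroxy)methyl}oxiran-2-yl]-2-(methoxymethoxy)phenyl}ethan-1-one (erythro epoxy alcohol, trans-epoxide) | O[C@@H](c2ccc(OCc9ccccc9)c(OCc9ccccc9)c2)[C@@H]3O[C@H]3c4cc(C(C)=O)c(OCOC)c(OCc9ccccc9)c4OCc9ccccc9 | intermediate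
12 | 2,3-dihydroxybenzaldehyde | O=Cc1cccc(O)c1O | starting material
13 | 2,3-bis(benzyloxy)benzaldehyde | O=Cc1cccc(OCc9ccccc9)c1OCc9ccccc9 | intermediate
14 | 2,3-bis(benzyloxy)phenyl formate | O=COc1cccc(OCc9ccccc9)c1OCc9ccccc9 | intermediate
15 | 2,3-bis(benzyloxy)phenol | Oc1cccc(OCc9ccccc9)c1OCc9ccccc9 | intermediate
16 | 1-{5-[(2S,3R)-3-{(R)-[2,3-bis(benzyloxy)phenoxy][3,4-bis(benzyloxy)phenyl]methyl}oxiran-2-yl]-3,4-bis(benzyloxy)-2-(methoxymethoxy)phenyl}ethan-1-one (threo aryl ether of the trans-epoxy carbinol) | c1ccc(OCc9ccccc9)c(OCc9ccccc9)c1O[C@H](c2ccc(OCc9ccccc9)c(OCc9ccccc9)c2)[C@@H]3O[C@H]3c4cc(C(C)=O)c(OCOC)c(OCc9ccccc9)c4OCc9ccccc9 | intermediate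
17 | 1-{3,4-bis(benzyloxy)-5-[(2R,3R,4R)-7,8-bis(benzyloxy)-2-[3,4-bis(benzyloxy)phenyl]-3-hydroxy-3,4-dihydro-2H-chromen-4-yl]-2-(methoxymethoxy)phenyl}ethan-1-one (2,3-cis-3,4-trans; C4 is R here and S in 24–26 only because the ranking of its two aryl groups changes, the geometry is the same) | CC(=O)c1c(OCOC)c(OCc9ccccc9)c(OCc9ccccc9)c(c1)[C@H]4c5ccc(OCc9ccccc9)c(OCc9ccccc9)c5O[C@H](c5ccc(OCc9ccccc9)c(OCc9ccccc9)c5)[C@@H]4O | intermediate
18 | 4-(benzyloxy)benzaldehyde | O=Cc1ccc(OCc9ccccc9)cc1 | starting material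
19 | (E)-1-{3,4-bis(benzyloxy)-5-[(2R,3R,4R)-7,8-bis(benzyloxy)-2-[3,4-bis(benzyloxy)phenyl]-3-hydroxy-3,4-dihydro-2H-chromen-4-yl]-2-(methoxymethoxy)phenyl}-3-[4-(benzyloxy)phenyl]prop-2-en-1-one | O=C(/C=C/c1ccc(OCc9ccccc9)cc1)c1c(OCOC)c(OCc9ccccc9)c(OCc9ccccc9)c(c1)[C@H]4c5ccc(OCc9ccccc9)c(OCc9ccccc9)c5O[C@H](c5ccc(OCc9ccccc9)c(OCc9ccccc9)c5)[C@@H]4O | intermediate
20 | {3,4-bis(benzyloxy)-5-[(2R,3R,4R)-7,8-bis(benzyloxy)-2-[3,4-bis(benzyloxy)phenyl]-3-hydroxy-3,4-dihydro-2H-chromen-4-yl]-2-(methoxymethoxy)phenyl}{(2R,3S)-3-[4-(benzyloxy)phenyl]oxiran-2-yl}methanone | O=C([C@@H]1O[C@H]1c1ccc(OCc9ccccc9)cc1)c1c(OCOC)c(OCc9ccccc9)c(OCc9ccccc9)c(c1)[C@H]4c5ccc(OCc9ccccc9)c(OCc9ccccc9)c5O[C@H](c5ccc(OCc9ccccc9)c(OCc9ccccc9)c5)[C@@H]4O | intermediate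
21 | 2-hydroxyaryl epoxy ketone: compound 20 with the methoxymethyl group replaced by hydrogen | O=C([C@@H]1O[C@H]1c1ccc(OCc9ccccc9)cc1)c1c(O)c(OCc9ccccc9)c(OCc9ccccc9)c(c1)[C@H]4c5ccc(OCc9ccccc9)c(OCc9ccccc9)c5O[C@H](c5ccc(OCc9ccccc9)c(OCc9ccccc9)c5)[C@@H]4O | intermediate
22 | (2R,3R)-7,8-bis(benzyloxy)-6-[(2R,3R,4R)-7,8-bis(benzyloxy)-2-[3,4-bis(benzyloxy)phenyl]-3-hydroxy-3,4-dihydro-2H-chromen-4-yl]-2-[4-(benzyloxy)phenyl]-3-hydroxy-2,3-dihydro-4H-chromen-4-one (lower ring C 2,3-trans) | O=C1[C@H](O)[C@@H](c2ccc(OCc9ccccc9)cc2)Oc2c(OCc9ccccc9)c(OCc9ccccc9)c(cc12)[C@H]4c5ccc(OCc9ccccc9)c(OCc9ccccc9)c5O[C@H](c5ccc(OCc9ccccc9)c(OCc9ccccc9)c5)[C@@H]4O | intermediate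
23 | (2R,3S)-7,8-bis(benzyloxy)-6-[(2R,3R,4R)-7,8-bis(benzyloxy)-2-[3,4-bis(benzyloxy)phenyl]-3-hydroxy-3,4-dihydro-2H-chromen-4-yl]-2-[4-(benzyloxy)phenyl]-4-oxo-3,4-dihydro-2H-chromen-3-yl formate (lower ring C 2,3-cis) | O=C1[C@@H](OC=O)[C@@H](c2ccc(OCc9ccccc9)cc2)Oc2c(OCc9ccccc9)c(OCc9ccccc9)c(cc12)[C@H]4c5ccc(OCc9ccccc9)c(OCc9ccccc9)c5O[C@H](c5ccc(OCc9ccccc9)c(OCc9ccccc9)c5)[C@@H]4O | intermediate
24 | (2R,3S)-6-[(2R,3R,4S)-2-(3,4-dihydroxyphenyl)-3,7,8-trihydroxy-3,4-dihydro-2H-chromen-4-yl]-7,8-dihydroxy-2-(4-hydroxyphenyl)-4-oxo-3,4-dihydro-2H-chromen-3-yl formate | O=C1[C@@H](OC=O)[C@@H](c2ccc(O)cc2)Oc2c(O)c(O)c(cc12)[C@H]4c5ccc(O)c(O)c5O[C@H](c5ccc(O)c(O)c5)[C@@H]4O | intermediate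
25 | (2R,3R,4R)-6-[(2R,3R,4S)-2-(3,4-dihydroxyphenyl)-3,7,8-trihydroxy-3,4-dihydro-2H-chromen-4-yl]-4,7,8-trihydroxy-2-(4-hydroxyphenyl)-3,4-dihydro-2H-chromen-3-yl formate (all-cis) | Oc1ccc([C@H]2Oc3c(cc([C@H]4c5ccc(O)c(O)c5O[C@H](c5ccc(O)c(O)c5)[C@@H]4O)c(O)c3O)[C@@H](O)[C@H]2OC=O)cc1 | intermediate
26 | (2R,3R,4R)-6-[(2R,3R,4S)-2-(3,4-dihydroxyphenyl)-3,7,8-trihydroxy-3,4-dihydro-2H-chromen-4-yl]-2-(4-hydroxyphenyl)-3,4-dihydro-2H-chromene-3,4,7,8-tetrol (upper unit 2,3-cis-3,4-trans, lower unit 2,3-cis-3,4-cis) | Oc1ccc([C@H]2Oc3c(cc([C@H]4c5ccc(O)c(O)c5O[C@H](c5ccc(O)c(O)c5)[C@@H]4O)c(O)c3O)[C@@H](O)[C@H]2O)cc1 | target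

Total step count: 17. Longest linear sequence: 13 steps (steps 1, 2, 3, 6, 7, 10, 11, 12, 13, 14, 15, 16, 17, from gallacetophenone).

Steps most likely to fail

Step 11. Ionisation of the Lewis-acid-bound epoxide may outrun ring closure, so that a 1,2-hydride shift to the C3 ketone (Meinwald rearrangement), capture of C4 by ring B of the upper unit, or loss of the methoxymethyl group competes with the 6-endo closure. The fallback sets out from 16. The epoxide is first opened at benzylic C4 by thiophenol (PhSH, Et3N, MeOH, 40 °C; SN2 with inversion) to give the anti β-hydroxy sulfide F1. AgBF4 in CH2Cl2 at −40 °C then removes sulfur as the silver thiolate and generates the C4 cation with no Lewis acid on O3; ring A should close on it with the lower aryl group trans to O3. This is the thiophilic activation of benzylic sulfides for arylation that is practised at C4 of flavan 4-thioethers. The route is rejoined at 17.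

Step 10. The oxyphosphonium of this electron-rich benzylic carbinol may ionise before the phenol arrives, which erodes the configuration at C2, or the neighbouring epoxide oxygen may take part. The fallback sets out from 6 and forms the aryl ether before the alkene and the epoxide exist. Alcohol 6 is oxidised with MnO2 in CH2Cl2 to the ynone F2. Corey–Bakshi–Shibata reduction with (S)-2-methyl-CBS-oxazaborolidine and catecholborane at −78 °C (aryl as the larger group) should give the (R)-propargylic alcohol F3. Mitsunobu etherification with phenol 15 (PPh3, DIAD, toluene) inverts it to the (S)-propargyl aryl ether F4. Cp2ZrHCl-catalysed hydroboration with pinacolborane gives the (E)-alkenylboronate F5, and Suzuki–Miyaura coupling with bromide 4 (Pd(dppf)Cl2, K3PO4, dioxane–water) gives the (E)-allyl aryl ether F6. Shi epoxidation with the enantiomer of the fructose-derived ketone (KHSO5 as 2KHSO5·KHSO4·K2SO4, K2CO3, MeCN–dimethoxymethane, 0 °C) should place the oxygen on the required face of the trans-alkene under reagent control at basic pH. The route is rejoined at 16.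

Step 15. The activated α-ketol may enolise or eliminate towards the flavonol instead of being displaced, or the cis ester may epimerise back to the trans series. The fallback sets out from 19 and makes the all-cis ring by hydrogenation. Brief treatment of 19 with HCl in MeOH at rt frees the phenol to give the 2'-hydroxychalcone F7. Algar–Flynn–Oyamada oxidation (H2O2, NaOH, MeOH–THF, 0 °C to rt) gives the benzylated flavonol F8. Hydrogenolysis over Pd(OH)2/C (H2, 1 atm) gives the free flavonol F9. Hydrogenation over Raney Ni (H2, 50 bar, EtOH, 50 °C) then adds three hydrogens to one face of lower ring C, the classical conversion of flavonols into 2,3-cis-3,4-cis-flavan-3,4-diols. Because the remote upper unit cannot choose the face, 26 should form together with its lower-unit diastereomer F10, from which it is separated by preparative reversed-phase HPLC. The route is rejoined at 26.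

Further compounds
F1 | step 11 | 1-{3,4-bis(benzyloxy)-5-[(1R,2S,3R)-3-[2,3-bis(benzyloxy)phenoxy]-3-[3,4-bis(benzyloxy)phenyl]-2-hydroxy-1-(phenylsulfanyl)propyl]-2-(methoxymethoxy)phenyl}ethan-1-one | c1ccc(OCc9ccccc9)c(OCc9ccccc9)c1O[C@H](c2ccc(OCc9ccccc9)c(OCc9ccccc9)c2)[C@H](O)[C@H](Sc2ccccc2)c4cc(C(C)=O)c(OCOC)c(OCc9ccccc9)c4OCc9ccccc9
F2 | step 10 | 1-[3,4-bis(benzyloxy)phenyl]prop-2-yn-1-one | C#CC(=O)c1ccc(OCc9ccccc9)c(OCc9ccccc9)c1
F3 | step 10 | (R)-1-[3,4-bis(benzyloxy)phenyl]prop-2-yn-1-ol | C#C[C@@H](O)c1ccc(OCc9ccccc9)c(OCc9ccccc9)c1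
F4 | step 10 | (S)-1,2-bis(benzyloxy)-3-({1-[3,4-bis(benzyloxy)phenyl]prop-2-yn-1-yl}oxy)benzene | C#C[C@H](Oc1cccc(OCc9ccccc9)c1OCc9ccccc9)c1ccc(OCc9ccccc9)c(OCc9ccccc9)c1
F5 | step 10 | (S,E)-2-{3-[2,3-bis(benzyloxy)phenoxy]-3-[3,4-bis(benzyloxy)phenyl]prop-1-en-1-yl}-4,4,5,5-tetramethyl-1,3,2-dioxaborolane | CC1(C)OB(/C=C/[C@H](Oc2cccc(OCc9ccccc9)c2OCc9ccccc9)c2ccc(OCc9ccccc9)c(OCc9ccccc9)c2)OC1(C)C
F6 | step 10 | (S,E)-1-{3,4-bis(benzyloxy)-5-[3-[2,3-bis(benzyloxy)phenoxy]-3-[3,4-bis(benzyloxy)phenyl]prop-1-en-1-yl]-2-(methoxymethoxy)phenyl}ethan-1-one | CC(=O)c1cc(/C=C/[C@H](Oc2cccc(OCc9ccccc9)c2OCc9ccccc9)c2ccc(OCc9ccccc9)c(OCc9ccccc9)c2)c(OCc9ccccc9)c(OCc9ccccc9)c1OCOC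
F7 | step 15 | (E)-1-{3,4-bis(benzyloxy)-5-[(2R,3R,4R)-7,8-bis(benzyloxy)-2-[3,4-bis(benzyloxy)phenyl]-3-hydroxy-3,4-dihydro-2H-chromen-4-yl]-2-hydroxyphenyl}-3-[4-(benzyloxy)phenyl]prop-2-en-1-one | O=C(/C=C/c1ccc(OCc9ccccc9)cc1)c1c(O)c(OCc9ccccc9)c(OCc9ccccc9)c(c1)[C@H]4c5ccc(OCc9ccccc9)c(OCc9ccccc9)c5O[C@H](c5ccc(OCc9ccccc9)c(OCc9ccccc9)c5)[C@@H]4O
F8 | step 15 | 7,8-bis(benzyloxy)-6-[(2R,3R,4R)-7,8-bis(benzyloxy)-2-[3,4-bis(benzyloxy)phenyl]-3-hydroxy-3,4-dihydro-2H-chromen-4-yl]-2-[4-(benzyloxy)phenyl]-3-hydroxy-4H-chromen-4-one | O=c1c(O)c(-c2ccc(OCc9ccccc9)cc2)oc2c(OCc9ccccc9)c(OCc9ccccc9)c(cc12)[C@H]4c5ccc(OCc9ccccc9)c(OCc9ccccc9)c5O[C@H](c5ccc(OCc9ccccc9)c(OCc9ccccc9)c5)[C@@H]4O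
F9 | step 15 | 6-[(2R,3R,4S)-2-(3,4-dihydroxyphenyl)-3,7,8-trihydroxy-3,4-dihydro-2H-chromen-4-yl]-3,7,8-trihydroxy-2-(4-hydroxyphenyl)-4H-chromen-4-one | O=c1c(O)c(-c2ccc(O)cc2)oc2c(O)c(O)c(cc12)[C@H]4c5ccc(O)c(O)c5O[C@H](c5ccc(O)c(O)c5)[C@@H]4O
F10 | step 15 | (2S,3S,4S)-6-[(2R,3R,4S)-2-(3,4-dihydroxyphenyl)-3,7,8-trihydroxy-3,4-dihydro-2H-chromen-4-yl]-2-(4-hydroxyphenyl)-3,4-dihydro-2H-chromene-3,4,7,8-tetrol | Oc1ccc([C@@H]2Oc3c(cc([C@H]4c5ccc(O)c(O)c5O[C@H](c5ccc(O)c(O)c5)[C@@H]4O)c(O)c3O)[C@H](O)[C@@H]2O)cc1
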